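## Structural features

The target is a 2-aryl-3-methyl-2,3-dihydrobenzofuran neolignan. Ring A (the benzo ring, with OMe at C7 and an (E)-prop-1-enyl group at C5) is fused through C3a and C7a to ring B (the dihydrofuran O1–C2–C3). Ring C (3-hydroxy-4,5-dimethoxyphenyl) sits on C2. The only stereocentres are the adjacent C2 (S, bearing ring C and O1) and C3 (S, bearing methyl), with aryl and methyl trans; the alkene is E. Three groups are fragile. The O1–C2 bond is a benzylic ether para to the ring C 4-methoxy group, so acid can ionise it and epimerise C2. The electron-rich styrene does not tolerate strong acid, electrophiles or hydrogenation. The ring C phenol must be masked whenever base and electrophiles are present. The real difficulty is the absolute configuration of the C2/C3 pair, because C3 carries only methyl, hydrogen and two carbon substituents and offers no handle for conventional asymmetric methods. The key step uses the fact that C2 is the single atom joining O1 to C3: the other four atoms, O1–C7a–C3a–C3, form an ortho-quinone methide of ring A, and C2 can be delivered as a one-carbon ylide that already carries ring C. The C5 substituent is para to O1 and can travel as a bromide until both stereocentres are in place.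

## Logic of the disconnections

19 ⇒ 16 + 17 (through 18). The C5–alkenyl bond and the O–Si bond on ring C are cut. This keeps the styrene away from the base, the ylide and the quinone methide of the annulation, and leaves only a cross-coupling and a fluoride treatment after the stereocentres exist. The forward step must keep the E geometry, must not touch C2 or C3, and must avoid acid. Coupling and desilylation are run in one flask because aqueous carbonate and the fluoride released from 17 would erode the silyl ether anyway.

16 ⇒ 3 + 12 (through 13, 14 and 15). The C2–C3 and O1–C2 bonds are cut, which is the [4+1] retron. One step then builds ring B, both ring bonds and both stereocentres from two fragments of similar size, neither of which needs its own carbon stereocentre. The demands are that 13 is intercepted by 14 faster than it tautomerises or dimerises, that the sulfide controls the face of 14, and that 15 closes to the trans ring.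

3 ⇒ 2 ⇒ 1. The benzylic C–S bond is cut, then the C–CH3 bond. The sulfinate is chosen as the leaving group because the phenoxide of 3 expels it under mild carbonate base to release 13. The stereocentre of 2 and 3 is destroyed in that elimination, so both can be racemic. The forward steps need two equivalents of the Grignard reagent (phenol first) and S-selective capture of the benzylic cation.

12 ⇒ 11 + 7. The S–CH2 bond is cut. Because 7 is C2-symmetric its two lone pairs are equivalent, so alkylation gives a single salt with no stereogenic sulfur. The hindered sulfide needs a silver-assisted alkylation and a non-nucleophilic counter-ion.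

11 ⇒ 10 ⇒ 9 ⇒ 8. These are functional-group changes only (C–Br, carbonyl reduction, O–Si). The phenol is silylated first so that no phenoxide can later compete with 14 for 13. The silyl ether must survive borohydride, PBr3 and carbonate and still leave with fluoride.

7 ⇒ 5 ⇒ 4 (through 6). Both C–S bonds are cut. Two SN2 displacements invert both carbinol centres, so the (2S,5S) sulfide requires the (2R,5R) diol. The antipode is fixed by C2: in 14 the aryl group lies syn to the sulfur lone pair and the α-methyl group cis to the ylide carbon screens one face. Attack of 13 on the open face, then inversion in the closure of 15, gives S at C2 from the (2S,5S) sulfide. The (2R,5R) sulfide, made from the (2S,5S) diol, would be expected to give the (2R,3R) mirror image of 16, so it is not used.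

## Other disconnections considered

Alternative 1: The cut is O1–C7a, made last. The open-chain (1S,2S) carbinol A1, whose ring A carries a triflate ortho to the side chain, would be closed to A2 (the methoxymethyl ether of 19) with Pd2(dba)3 (zerovalent palladium), t-BuXPhos and K3PO4. Acid would then free the phenol.
- In its favour: the bond formed involves neither stereocentre, so the closure is retentive by mechanism, and both centres can be set and checked before the ring exists. On this point Alternative 1 is the better plan, since the chosen route relies on reagent control in the ring-forming step itself. The propenyl group can be present from the start, which is equal to the chosen plan in end-game length (one deprotection after the key step).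
- Against it: the palladium alkoxide of a secondary benzylic carbinol can undergo β-hydride elimination, which would oxidise C2 and make C3 epimerisable. The triflate is flanked by two ortho substituents on an electron-rich ring, so oxidative addition is slow and S–O cleavage by phosphate competes. The final acidic removal of the methoxymethyl group threatens the para-methoxybenzylic O1–C2 bond and the styrene, whereas the chosen route ends with fluoride.
- Comparison: building A1 needs an acyclic diad with an aryl group on each stereocentre, for which no aldol-type solution exists, and is expected to take clearly more steps than the six-step longest sequence of the chosen plan.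

Alternative 2: The cuts are O1–C2 and the cyclopropane bond between C2 and the carbon that becomes the C3 methyl. The trans-diarylcyclopropane A3, with a free ortho phenol on ring A, would be treated with catalytic TfOH in hexafluoroisopropanol. Protonation of the CH2 carbon breaks its bond to C2, and the phenol captures the ring C benzylic cation to give the ester A4.
- In its favour: the step is an isomerisation that keeps every atom, needs no metal and only catalytic acid. On atom economy it is better than the chosen key step, which discards a sulfinate and uses a stoichiometric (though recoverable) chiral sulfide. Only the ring A-bearing cyclopropane carbon has to be controlled, because C2 is set by the trans-selective closure and can equilibrate to trans under the same acid.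
- Against it: an enantioenriched A3 needs an asymmetric cyclopropanation of an electron-rich stilbene or a chiral cyclopropyl coupling partner, which costs several steps. Protonolysis must break the CH2–C2 bond and not the C2–C3 bond, which would lead to a six-membered ring. The cation next to C3–H can lose that proton or shift hydride, which would erase the one controlled centre. TfOH is also a threat to the aryl silyl ether.
- Comparison: the ester at C5 of A4 still has to become the (E)-propenyl group (partial reduction and E-selective ethylidenation) before desilylation, against one operation in the chosen plan. The chosen route is shorter and has no cationic centre next to C3.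

Alternative 3: The cut is C2–C3. The ring A aryldiazoacetate A5, whose phenol oxygen carries the ring C benzyl group, would be decomposed with Rh2(R-PTTL)4 or its enantiomer (divalent rhodium), whichever gives S at C2. The carbenoid inserts into the O–CH2 bond by a 1,5 C–H insertion to give the cis ester A6.
- In its favour: the chiral information is catalytic, which is better than the stoichiometric sulfide of the chosen route. Intramolecular insertion next to an ether oxygen is a well-understood five-membered closure. The aryl bromide is carried exactly as in the chosen plan, so the two are equal on the late cross-coupling.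
- Against it: A6 has the wrong relative configuration and the wrong oxidation level at C3. Base epimerisation at C3, then reduction, activation and hydride displacement are needed to turn the ester into methyl, all beside an aryl bromide, before coupling and acidic removal of the methoxymethyl group. The electron-rich ring C and the ether oxygen invite aromatic cycloaddition and oxonium ylide formation in competition with insertion. A diazo compound must be made and handled.
- Comparison: at least six operations follow the key step, against one in the chosen plan, and C3 is set only indirectly by thermodynamic epimerisation. The chosen [4+1] sets C2 and C3 directly at the final oxidation level.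

Key step: step 9

Remark on the chemistry: the sense of induction is assigned from the accepted model for 2,5-dimethylthiolanium benzylides and is assumed to carry over from aldehydes to the quinone methide. The same attack that gives (S,S)-epoxides from the (2R,5R) sulfide gives R at C2 here, because ring C outranks C3 whereas an epoxide carbon outranks aryl.

## Route

Step 1
Reactants: 1 5-bromo-2-hydroxy-3-methoxybenzaldehyde
Product: 2 4-bromo-2-(1-hydroxyethyl)-6-methoxyphenol (racemic)
Conditions: MeMgBr (2.5 equiv), THF, −78 → 0 °C; aq NH4Cl
Reagents that add atoms: methylmagnesium bromide, C[Mg]Br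
Why: Grignard addition to the aldehyde; the first equivalent deprotonates the phenol and the second adds to the carbonyl, while the aryl bromide is inert to MeMgBr at this temperature. The new centre is racemic and is destroyed in step 9.

Step 2
Reactants: 2 4-bromo-2-(1-hydroxyethyl)-6-methoxyphenol
Product: 3 4-bromo-2-methoxy-6-[1-(4-methylphenylsulfonyl)ethyl]phenol (racemic)
Conditions: p-TolSO2Na (2 equiv), HCO2H–H2O (1:1), rt
Reagents that add atoms: sodium 4-methylbenzenesulfinate, Cc1ccc(cc1)S(=O)[O-].[Na+]
Why: Acid-promoted SN1 substitution; the ortho-hydroxy group assists ionisation of the benzylic alcohol and the sulfinate captures the cation at sulfur, the sulfone being the thermodynamic product. The centre is racemic and irrelevant.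

Step 3
Reactants: 4 (2R,5R)-hexane-2,5-diol
Product: 5 (2R,5R)-hexane-2,5-diyl dimethanesulfonate
Conditions: MsCl, Et3N, CH2Cl2, −20 → 0 °C
Reagents that add atoms: methanesulfonyl chloride, CS(=O)(=O)Cl
Why: O-Sulfonylation of both secondary alcohols; no C–O bond is broken, so both centres are retained.

Step 4
Reactants: 5 (2R,5R)-hexane-2,5-diyl dimethanesulfonate
Product: 7 (2S,5S)-2,5-dimethylthiolane, via thiolate monomesylate 6 (not isolated)
Conditions: Na2S·9H2O, DMSO, rt; pentane extraction, distillation
Reagents that add atoms: sodium sulfide, [Na+].[Na+].[S-2]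
Why: Two consecutive SN2 displacements by sulfur, the second a 5-exo-tet closure; each inverts its carbon, so the (2R,5R) dimesylate gives the (2S,5S) sulfide.

Step 5
Reactants: 8 3-hydroxy-4,5-dimethoxybenzaldehyde
Product: 9 3-[(tert-butyldimethylsilyl)oxy]-4,5-dimethoxybenzaldehyde
Conditions: TBSCl, imidazole, DMF, rt
Reagents that add atoms: tert-butyldimethylsilyl chloride, CC(C)(C)[Si](C)(C)Cl
Why: Standard phenol silylation; the silyl ether keeps a ring C phenoxide from adding to the quinone methide in step 9 and is removed by fluoride without acid.

Step 6
Reactants: 9 3-[(tert-butyldimethylsilyl)oxy]-4,5-dimethoxybenzaldehyde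
Product: 10 {3-[(tert-butyldimethylsilyl)oxy]-4,5-dimethoxyphenyl}methanol
Conditions: NaBH4, MeOH, 0 °C
Reagents that add atoms: none
Why: Borohydride reduction of an aryl aldehyde; short exposure at 0 °C leaves the aryl silyl ether intact.

Step 7
Reactants: 10 {3-[(tert-butyldimethylsilyl)oxy]-4,5-dimethoxyphenyl}methanol
Product: 11 [5-(bromomethyl)-2,3-dimethoxyphenoxy](tert-butyl)dimethylsilane
Conditions: PBr3 (0.4 equiv), Et2O, 0 °C; aq NaHCO3; used at once
Reagents that add atoms: phosphorus tribromide, BrP(Br)Br
Why: Conversion of a benzylic alcohol to the bromide through its phosphite ester; the by-product is water-soluble, so the reactive bromide needs no chromatography.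

Step 8
Reactants: 11 [5-(bromomethyl)-2,3-dimethoxyphenoxy](tert-butyl)dimethylsilane; 7 (2S,5S)-2,5-dimethylthiolane
Product: 12 (2S,5S)-1-{3-[(tert-butyldimethylsilyl)oxy]-4,5-dimethoxybenzyl}-2,5-dimethylthiolan-1-ium tetrafluoroborate
Conditions: AgBF4, 7 (1.2 equiv), CH2Cl2, 0 °C → rt, dark; filter; precipitate with Et2O
Reagents that add atoms: silver tetrafluoroborate, [Ag+].F[B-](F)(F)F
Why: Silver-assisted S-alkylation of a sulfide by a benzylic bromide; the two lone pairs of the C2-symmetric sulfide are equivalent, so one salt forms and sulfur is not stereogenic, and tetrafluoroborate cannot dealkylate the salt.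

Step 9
Reactants: 3 4-bromo-2-methoxy-6-[1-(4-methylphenylsulfonyl)ethyl]phenol; 12 (2S,5S)-1-{3-[(tert-butyldimethylsilyl)oxy]-4,5-dimethoxybenzyl}-2,5-dimethylthiolan-1-ium tetrafluoroborate
Product: 16 (2S,3S)-5-bromo-2-{3-[(tert-butyldimethylsilyl)oxy]-4,5-dimethoxyphenyl}-7-methoxy-3-methyl-2,3-dihydro-1-benzofuran, via ortho-quinone methide 13 (not isolated), via sulfonium ylide 14 (not isolated), via betaine 15 (not isolated)
Conditions: Cs2CO3 (3 equiv), 12 (1.3 equiv), CH2Cl2, −20 → 0 °C, 3 added in CH2Cl2 over 6 h
Reagents that add atoms: none
Why: Cs2CO3 deprotonates the phenol of 3, which expels p-toluenesulfinate (E1cB) to give 13, and the same base reversibly deprotonates 12 to 14. The ylide carbon of 14 adds to the exocyclic carbon of 13, forming C2–C3 and restoring the aromatic phenoxide in 15, whose oxygen displaces the sulfide by a 5-exo-tet SN2 with inversion at C2, forming O1–C2 and closing ring B. The closest known reaction type is the [4+1] annulation of sulfonium ylides with ortho-quinone methides released from 2-(1-sulfonylalkyl)phenols, which gives trans-2,3-dihydrobenzofurans, combined with the face control that C2-symmetric thiolanium benzylides show in epoxidation. C2 is controlled by the sulfide: ring C lies syn to the sulfur lone pair, the α-methyl group cis to the ylide carbon blocks one face, and attack on the open face followed by inversion should give S from the (2S,5S) salt. C3 is set relative to C2: only the betaine with ring C and methyl anti reaches the backside-displacement geometry without eclipsing them, so the ring closes trans (3S). The step needs capture of 13 to outrun its tautomerisation to the vinylphenol, its dimerisation, and O-benzylation of the phenoxide by 12. Low temperature, slow addition of 3 into an excess of 12, and the E geometry of 13 (methyl turned away from the carbonyl oxygen) are meant to secure this. The aryl bromide and the silyl ether are inert to carbonate in CH2Cl2, and 7 is released and can be recovered.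

Step 10
Reactants: 16 (2S,3S)-5-bromo-2-{3-[(tert-butyldimethylsilyl)oxy]-4,5-dimethoxyphenyl}-7-methoxy-3-methyl-2,3-dihydro-1-benzofuran; 17 potassium (E)-prop-1-enyltrifluoroborate
Product: 19 5-[(2S,3S)-7-methoxy-3-methyl-5-[(E)-prop-1-enyl]-2,3-dihydro-1-benzofuran-2-yl]-2,3-dimethoxyphenol, via silyl ether 18 (not isolated)
Conditions: PdCl2(dppf)·CH2Cl2 (5 mol %), Cs2CO3 (3 equiv), THF–H2O (10:1), 70 °C; then TBAF, THF, rt; aq NH4Cl
Reagents that add atoms: none
Why: Suzuki–Miyaura coupling of the aryl bromide with an alkenyltrifluoroborate (the divalent palladium precatalyst is reduced in the flask to zerovalent palladium); transmetalation retains the E geometry, and fluoride then cleaves the aryl silyl ether. No acid is used and neither C2 nor C3 is touched; running both operations in one flask brings any silyl ether already lost during coupling to the same product.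

## Compound list

1 | 5-bromo-2-hydroxy-3-methoxybenzaldehyde | O=Cc1cc(Br)cc(OC)c1O | starting material
2 | 4-bromo-2-(1-hydroxyethyl)-6-methoxyphenol (racemic) | CC(O)c1cc(Br)cc(OC)c1O | intermediate
3 | 4-bromo-2-methoxy-6-[1-(4-methylphenylsulfonyl)ethyl]phenol (racemic) | CC(c1cc(Br)cc(OC)c1O)S(=O)(=O)c1ccc(C)cc1 | intermediate
4 | (2R,5R)-hexane-2,5-diol | C[C@@H](O)CC[C@@H](C)O | starting material
5 | (2R,5R)-hexane-2,5-diyl dimethanesulfonate | C[C@@H](OS(C)(=O)=O)CC[C@@H](C)OS(C)(=O)=O | intermediate
6 | sodium (2S,5R)-5-(methylsulfonyloxy)hexane-2-thiolate | C[C@H]([S-])CC[C@@H](C)OS(C)(=O)=O.[Na+] | intermediate (not isolated)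
7 | (2S,5S)-2,5-dimethylthiolane | C[C@H]1CC[C@H](C)S1 | intermediate
8 | 3-hydroxy-4,5-dimethoxybenzaldehyde | O=Cc1cc(O)c(OC)c(OC)c1 | starting material
9 | 3-[(tert-butyldimethylsilyl)oxy]-4,5-dimethoxybenzaldehyde | O=Cc1cc(O[Si](C)(C)C(C)(C)C)c(OC)c(OC)c1 | intermediate
10 | {3-[(tert-butyldimethylsilyl)oxy]-4,5-dimethoxyphenyl}methanol | OCc1cc(O[Si](C)(C)C(C)(C)C)c(OC)c(OC)c1 | intermediate
11 | [5-(bromomethyl)-2,3-dimethoxyphenoxy](tert-butyl)dimethylsilane | BrCc1cc(O[Si](C)(C)C(C)(C)C)c(OC)c(OC)c1 | intermediate
12 | (2S,5S)-1-{3-[(tert-butyldimethylsilyl)oxy]-4,5-dimethoxybenzyl}-2,5-dimethylthiolan-1-ium tetrafluoroborate | C[C@H]1CC[C@H](C)[S+]1Cc1cc(O[Si](C)(C)C(C)(C)C)c(OC)c(OC)c1.F[B-](F)(F)F | intermediate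
13 | (6E)-4-bromo-6-ethylidene-2-methoxycyclohexa-2,4-dien-1-one | C/C=C1\C=C(Br)C=C(OC)C1=O | intermediate (not isolated)
14 | {3-[(tert-butyldimethylsilyl)oxy]-4,5-dimethoxyphenyl}[(2S,5S)-2,5-dimethylthiolan-1-ium-1-yl]methanide | C[C@H]1CC[C@H](C)[S+]1[CH-]c1cc(O[Si](C)(C)C(C)(C)C)c(OC)c(OC)c1 | intermediate (not isolated)
15 | 4-bromo-2-methoxy-6-[(1R,2S)-1-{3-[(tert-butyldimethylsilyl)oxy]-4,5-dimethoxyphenyl}-1-[(2S,5S)-2,5-dimethylthiolan-1-ium-1-yl]propan-2-yl]phenolate | [O-]c1c(OC)cc(Br)cc1[C@H](C)[C@H](c1cc(O[Si](C)(C)C(C)(C)C)c(OC)c(OC)c1)[S+]1[C@@H](C)CC[C@@H]1C | intermediate (not isolated)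
16 | (2S,3S)-5-bromo-2-{3-[(tert-butyldimethylsilyl)oxy]-4,5-dimethoxyphenyl}-7-methoxy-3-methyl-2,3-dihydro-1-benzofuran | Brc1cc(OC)c2c(c1)[C@H](C)[C@@H](c1cc(O[Si](C)(C)C(C)(C)C)c(OC)c(OC)c1)O2 | intermediate
17 | potassium (E)-prop-1-enyltrifluoroborate | C/C=C/[B-](F)(F)F.[K+] | starting material
18 | tert-butyl{5-[(2S,3S)-7-methoxy-3-methyl-5-[(E)-prop-1-enyl]-2,3-dihydro-1-benzofuran-2-yl]-2,3-dimethoxyphenoxy}dimethylsilane | C/C=C/c1cc(OC)c2c(c1)[C@H](C)[C@@H](c1cc(O[Si](C)(C)C(C)(C)C)c(OC)c(OC)c1)O2 | intermediate (not isolated)
19 | 5-[(2S,3S)-7-methoxy-3-methyl-5-[(E)-prop-1-enyl]-2,3-dihydro-1-benzofuran-2-yl]-2,3-dimethoxyphenol | C/C=C/c1cc(OC)c2c(c1)[C@H](C)[C@@H](c1cc(O)c(OC)c(OC)c1)O2 | target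

## Step count and least certain steps

Total step count: 10. Longest linear sequence: 6 steps (steps 5, 6, 7, 8, 9 and 10, from 8).

Step 9 (key step). The most likely failure is incomplete discrimination between the two faces of 14. The sulfide's face control is established for aldehydes, not for a planar and very reactive quinone methide, and any reversibility in forming 15 would erode it further. Behind this stands loss of 13 by tautomerisation to the vinylphenol before the dilute ylide captures it. The fallback replaces reagent control by resolution; it sets out from 11 and 3 and returns at 16. Bromide 11 is alkylated onto thiolane (AgBF4, CH2Cl2) to give the achiral salt 1-{3-[(tert-butyldimethylsilyl)oxy]-4,5-dimethoxybenzyl}thiolan-1-ium tetrafluoroborate F1. F1 and 3 under the Cs2CO3 conditions of step 9 should give racemic trans-5-bromo-2-{3-[(tert-butyldimethylsilyl)oxy]-4,5-dimethoxyphenyl}-7-methoxy-3-methyl-2,3-dihydro-1-benzofuran F2. Preparative chromatography on an amylose tris(3,5-dimethylphenylcarbamate) phase then separates the enantiomers; the (2S,3S) half is 16 and the mirror-image half is set aside.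

Step 8. S-Alkylation of the α,α'-disubstituted sulfide may be slow. The silver-activated benzylic cation could then alkylate another electron-rich ring (oligomerisation), and 11 itself may degrade before use. The fallback avoids the bromide and the silver salt; it sets out from 8 and 7 and returns at 12. Aldehyde 8 is reduced (NaBH4, MeOH) to 5-(hydroxymethyl)-2,3-dimethoxyphenol F3. F3 is condensed with 7 by HBF4·OEt2 in CH2Cl2 (acid-promoted SN1 alkylation of the sulfide by the benzylic alcohol) to give (2S,5S)-1-(3-hydroxy-4,5-dimethoxybenzyl)-2,5-dimethylthiolan-1-ium tetrafluoroborate F4. The phenol of F4 is silylated with N-(tert-butyldimethylsilyl)-N-methyltrifluoroacetamide in MeCN, a neutral silyl donor that leaves the counter-ion unchanged, to give 12.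

Step 10. Oxidative addition into the electron-rich bromide (para to O1) may be slow enough for protodeboronation of 17 to compete, and palladium hydride species could erode the alkene geometry. The fallback separates C–C bond formation from setting the geometry; it sets out from 16 and returns at 18. Compound 16 is coupled with allylboronic acid pinacol ester (Pd(PPh3)4, CsF, THF, 65 °C) to give tert-butyl{5-[(2S,3S)-7-methoxy-3-methyl-5-(prop-2-enyl)-2,3-dihydro-1-benzofuran-2-yl]-2,3-dimethoxyphenoxy}dimethylsilane F5. The allyl group is isomerised into conjugation with RuClH(CO)(PPh3)3 in toluene at 80 °C, which should give the thermodynamically favoured E isomer 18. TBAF in THF then gives 19.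

Step 2. The acid-generated benzylic cation may self-condense or lose a proton to the vinylphenol faster than the moderately nucleophilic sulfinate captures it. The fallback uses a better nucleophile and adjusts the oxidation level afterwards; it sets out from 2 and returns at 3. Alcohol 2 is treated with 4-methylbenzenethiol and catalytic p-toluenesulfonic acid in CH2Cl2 to give 4-bromo-2-methoxy-6-[1-(4-methylphenylsulfanyl)ethyl]phenol F6 (racemic). F6 is oxidised with mCPBA (2.2 equiv, CH2Cl2, 0 °C) to 3.

## Further compounds

F1 | step 9 | 1-{3-[(tert-butyldimethylsilyl)oxy]-4,5-dimethoxybenzyl}thiolan-1-ium tetrafluoroborate | C1CC[S+](C1)Cc1cc(O[Si](C)(C)C(C)(C)C)c(OC)c(OC)c1.F[B-](F)(F)F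
F2 | step 9 | racemic trans-5-bromo-2-{3-[(tert-butyldimethylsilyl)oxy]-4,5-dimethoxyphenyl}-7-methoxy-3-methyl-2,3-dihydro-1-benzofuran (both enantiomers shown) | Brc1cc(OC)c2c(c1)[C@H](C)[C@@H](c1cc(O[Si](C)(C)C(C)(C)C)c(OC)c(OC)c1)O2.Brc1cc(OC)c2c(c1)[C@@H](C)[C@H](c1cc(O[Si](C)(C)C(C)(C)C)c(OC)c(OC)c1)O2
F3 | step 8 | 5-(hydroxymethyl)-2,3-dimethoxyphenol | OCc1cc(O)c(OC)c(OC)c1
F4 | step 8 | (2S,5S)-1-(3-hydroxy-4,5-dimethoxybenzyl)-2,5-dimethylthiolan-1-ium tetrafluoroborate | C[C@H]1CC[C@H](C)[S+]1Cc1cc(O)c(OC)c(OC)c1.F[B-](F)(F)F
F5 | step 10 | tert-butyl{5-[(2S,3S)-7-methoxy-3-methyl-5-(prop-2-enyl)-2,3-dihydro-1-benzofuran-2-yl]-2,3-dimethoxyphenoxy}dimethylsilane | C=CCc1cc(OC)c2c(c1)[C@H](C)[C@@H](c1cc(O[Si](C)(C)C(C)(C)C)c(OC)c(OC)c1)O2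
F6 | step 2 | 4-bromo-2-methoxy-6-[1-(4-methylphenylsulfanyl)ethyl]phenol (racemic) | CC(Sc1ccc(C)cc1)c1cc(Br)cc(OC)c1O
A1 | alternative 1 | (1S,2S)-1-[3-(methoxymethoxy)-4,5-dimethoxyphenyl]-2-{3-methoxy-5-[(E)-prop-1-enyl]-2-(trifluoromethylsulfonyloxy)phenyl}propan-1-ol | C/C=C/c1cc(OC)c(OS(=O)(=O)C(F)(F)F)c(c1)[C@H](C)[C@@H](c1cc(OCOC)c(OC)c(OC)c1)O
A2 | alternative 1 | (2S,3S)-7-methoxy-2-[3-(methoxymethoxy)-4,5-dimethoxyphenyl]-3-methyl-5-[(E)-prop-1-enyl]-2,3-dihydro-1-benzofuran | C/C=C/c1cc(OC)c2c(c1)[C@H](C)[C@@H](c1cc(OCOC)c(OC)c(OC)c1)O2
A3 | alternative 2 | methyl 3-[(1R,2R)-2-{3-[(tert-butyldimethylsilyl)oxy]-4,5-dimethoxyphenyl}cyclopropyl]-4-hydroxy-5-methoxybenzoate | COC(=O)c1cc(OC)c(O)c(c1)[C@@H]1C[C@H]1c1cc(O[Si](C)(C)C(C)(C)C)c(OC)c(OC)c1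
A4 | alternative 2 | methyl (2S,3S)-2-{3-[(tert-butyldimethylsilyl)oxy]-4,5-dimethoxyphenyl}-7-methoxy-3-methyl-2,3-dihydro-1-benzofuran-5-carboxylate | COC(=O)c1cc(OC)c2c(c1)[C@H](C)[C@@H](c1cc(O[Si](C)(C)C(C)(C)C)c(OC)c(OC)c1)O2
A5 | alternative 3 | methyl 2-[5-bromo-3-methoxy-2-{[3-(methoxymethoxy)-4,5-dimethoxyphenyl]methoxy}phenyl]-2-diazoacetate | COC(=O)C(=[N+]=[N-])c1cc(Br)cc(OC)c1OCc1cc(OCOC)c(OC)c(OC)c1
A6 | alternative 3 | methyl (2S,3R)-5-bromo-7-methoxy-2-[3-(methoxymethoxy)-4,5-dimethoxyphenyl]-2,3-dihydro-1-benzofuran-3-carboxylate (cis) | Brc1cc(OC)c2c(c1)[C@@H](C(=O)OC)[C@@H](c1cc(OCOC)c(OC)c(OC)c1)O2
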